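**Retrosynthetic overview**
1. The 14-membered ring (the only ring) is closed last by intramolecular Horner–Wadsworth–Emmons olefination at C1=C2, which also sets the E-enoate.
2. C14–C1 comes from alkylation of trimethyl phosphonoacetate; C14 itself is inserted as a one-carbon unit from thioanisole (PhSCH2Li on the C13 allylic chloride, then sulfide-to-iodide exchange).
3. C5–C6 comes from Cu-catalysed coupling of the Grignard reagent of the C4 fragment with 8-bromogeranyl acetate, which supplies both ring E-alkenes.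
4. Key step: Cu-catalysed enantioselective SN2′ desymmetrisation of (E)-1,4-dibromobut-2-ene by the complete side-chain alkenyl nucleophile; it sets C4 and leaves a CH2Br and a vinyl handle.
5. The side-chain alkenyl iodide comes from prenyl bromide and propynylmagnesium bromide by hydrozirconation–iodination.

Assumption: (R,R)-Taniaphos is taken to give the 3R bromide 9 in step 3; if a pilot run shows the opposite sense, the enantiomeric ligand is used.

**Route**

Step 1
Reactants: 1 1-bromo-3-methylbut-2-ene (prenyl bromide); 2 prop-1-yn-1-ylmagnesium bromide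
Product: 3 6-methylhept-5-en-2-yne
Conditions: CuCl (5 mol%), THF, 0 °C → rt
Reagents that add atoms: none
Why: Cu(I)-catalysed alkynyl–allyl coupling, in which the alkynylcopper attacks the primary allylic bromide in SN2 fashion to give the skipped enyne; no stereocentre is formed.

Step 2
Reactants: 3 6-methylhept-5-en-2-yne
Product: 5 (2E)-2-iodo-6-methylhepta-2,5-diene, via alkenylzirconocene chloride 4 (not isolated)
Conditions: Cp2Zr(H)Cl (2 equiv), THF, 50 °C, 1 h; then I2, 0 °C
Reagents that add atoms: iodine, II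
Why: Hydrozirconation–iodination: syn addition under equilibrating conditions puts Zr on the less hindered, methyl-bearing alkyne carbon, and iodinolysis with retention gives the E iodide (about 10% regioisomer expected, removed by chromatography).

Step 3
Reactants: 5 (2E)-2-iodo-6-methylhepta-2,5-diene; 6 (2E)-1,4-dibromobut-2-ene
Product: 9 (3R,4E)-3-(bromomethyl)-4,8-dimethylnona-1,4,7-triene, via alkenyllithium 7 (not isolated), via alkenylmagnesium bromide 8 (not isolated)
Conditions: t-BuLi (2.0 equiv), Et2O, −78 °C; MgBr2·OEt2; then slow addition to 6 (1.2 equiv), CuBr·SMe2 (5 mol%), (R,R)-Taniaphos (6 mol%), CH2Cl2, −78 °C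
Reagents that add atoms: none
Why: Proposed new method: the chiral alkenyl-copper(I) complex attacks one enantiotopic face of the symmetric dibromide anti to a leaving bromide, and the resulting γ-σ-allyl copper(III) species reductively eliminates quickly (sp2 ligand), so the E-alkenyl group is delivered SN2′ with retention of its geometry, setting C4 as R and leaving an unreactive homoallylic CH2Br plus a vinyl group; the closest known reactions are the Cu/Taniaphos SN2′ desymmetrisation of this same dibromide by alkyl Grignard reagents and Cu-catalysed enantioselective allylic substitution with alkenyl-metal nucleophiles.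

Step 4
Reactants: 10 geranyl acetate
Product: 11 (2E,6E)-8-hydroxy-3,7-dimethylocta-2,6-dien-1-yl acetate
Conditions: SeO2 (0.1 equiv), t-BuOOH (70% aq., 2 equiv), salicylic acid (0.1 equiv), CH2Cl2, rt; NaBH4, MeOH, 0 °C on the crude to return over-oxidised enal
Reagents that add atoms: tert-butyl hydroperoxide, CC(C)(C)OO
Why: SeO2-catalysed allylic oxidation (ene reaction then [2,3]-shift) is selective for the E-methyl group of the terminal trisubstituted alkene, giving the E allylic alcohol.

Step 5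
Reactants: 11 (2E,6E)-8-hydroxy-3,7-dimethylocta-2,6-dien-1-yl acetate
Product: 12 (2E,6E)-8-bromo-3,7-dimethylocta-2,6-dien-1-yl acetate
Conditions: CBr4, PPh3, CH2Cl2, 0 °C
Reagents that add atoms: carbon tetrabromide, BrC(Br)(Br)Br
Why: Appel bromination of the primary allylic alcohol proceeds by SN2 without allylic shift or loss of E geometry and leaves the acetate intact.

Step 6
Reactants: 9 (3R,4E)-3-(bromomethyl)-4,8-dimethylnona-1,4,7-triene; 12 (2E,6E)-8-bromo-3,7-dimethylocta-2,6-dien-1-yl acetate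
Product: 14 (2E,6E,10R,11E)-10-ethenyl-3,7,11,15-tetramethylhexadeca-2,6,11,14-tetraen-1-yl acetate, via alkylmagnesium bromide 13 (not isolated)
Conditions: Mg turnings (activated), THF, 0 °C, used at once; then 12 (0.95 equiv), Li2CuCl4 (3 mol%), THF, −78 → −20 °C
Reagents that add atoms: none
Why: Kochi-type Cu-catalysed Grignard coupling at the primary allylic bromide (SN2, E retained) forms C5–C6 faster than attack on the acetate at low temperature, and C4 is not involved.

Step 7
Reactants: 14 (2E,6E,10R,11E)-10-ethenyl-3,7,11,15-tetramethylhexadeca-2,6,11,14-tetraen-1-yl acetate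
Product: 16 (2E,6E,10R)-3,7-dimethyl-10-[(2E)-6-methylhepta-2,5-dien-2-yl]dodeca-2,6-diene-1,12-diol, via B-alkyl-9-BBN adduct 15 (not isolated)
Conditions: 9-BBN (1.2 equiv), THF, 0 °C → rt; then 3 M NaOH, 30% H2O2, 0 °C → rt
Reagents that add atoms: hydrogen peroxide, OO
Why: Hydroboration–oxidation: 9-BBN adds anti-Markovnikov only to the monosubstituted vinyl group in the presence of four trisubstituted alkenes, and the alkaline oxidation also saponifies the acetate.

Step 8
Reactants: 16 (2E,6E,10R)-3,7-dimethyl-10-[(2E)-6-methylhepta-2,5-dien-2-yl]dodeca-2,6-diene-1,12-diol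
Product: 17 (3R,6E,10E)-12-chloro-6,10-dimethyl-3-[(2E)-6-methylhepta-2,5-dien-2-yl]dodeca-6,10-dien-1-ol
Conditions: NCS (1.1 equiv), Me2S (1.2 equiv), CH2Cl2, −20 → 0 °C
Reagents that add atoms: N-chlorosuccinimide, O=C1CCC(=O)N1Cl
Why: Corey–Kim chlorination converts only the allylic alcohol (chloride displaces the allylic alkoxysulfonium group), while the saturated primary alcohol is returned on work-up; E geometry is kept.

Step 9
Reactants: 17 (3R,6E,10E)-12-chloro-6,10-dimethyl-3-[(2E)-6-methylhepta-2,5-dien-2-yl]dodeca-6,10-dien-1-ol; 18 (methylsulfanyl)benzene (thioanisole)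
Product: 20 (3R,6E,10E)-6,10-dimethyl-3-[(2E)-6-methylhepta-2,5-dien-2-yl]-13-(phenylsulfanyl)trideca-6,10-dien-1-ol, via (phenylsulfanyl)methyllithium 19 (not isolated)
Conditions: 18 (2.5 equiv), n-BuLi, DABCO, THF, 0 °C; then 17, −78 °C → rt
Reagents that add atoms: none
Why: SN2 alkylation of the sulfur-stabilised carbanion at the primary allylic chloride adds C14 (first stage of the Corey–Jautelat one-carbon homologation); one extra equivalent of carbanion is consumed by the hydroxyl group.

Step 10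
Reactants: 20 (3R,6E,10E)-6,10-dimethyl-3-[(2E)-6-methylhepta-2,5-dien-2-yl]-13-(phenylsulfanyl)trideca-6,10-dien-1-ol
Product: 22 (3R,6E,10E)-13-iodo-6,10-dimethyl-3-[(2E)-6-methylhepta-2,5-dien-2-yl]trideca-6,10-dien-1-ol, via S-methylsulfonium iodide 21 (not isolated)
Conditions: MeI (10 equiv), NaI (2 equiv), DMF, 70 °C
Reagents that add atoms: iodomethane, CI
Why: Sulfide-to-iodide exchange: S-methylation makes thioanisole a leaving group, which iodide displaces by SN2 at the primary homoallylic carbon; alkenes and the free alcohol are inert.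

Step 11
Reactants: 22 (3R,6E,10E)-13-iodo-6,10-dimethyl-3-[(2E)-6-methylhepta-2,5-dien-2-yl]trideca-6,10-dien-1-ol; 23 trimethyl phosphonoacetate
Product: 25 methyl (5E,9E,13R)-2-(dimethoxyphosphoryl)-15-hydroxy-6,10-dimethyl-13-[(2E)-6-methylhepta-2,5-dien-2-yl]pentadeca-5,9-dienoate (both C2 epimers), via sodium phosphonoacetate enolate 24 (not isolated)
Conditions: 23 (3 equiv), NaH (2.8 equiv), DMF, 0 °C; then 22, 50 °C
Reagents that add atoms: none
Why: C-alkylation of the stabilised phosphonate carbanion by the primary iodide forms C14–C1; the excess anion suppresses dialkylation and is too weak a base to deprotonate the alcohol.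

Step 12
Reactants: 25 methyl (5E,9E,13R)-2-(dimethoxyphosphoryl)-15-hydroxy-6,10-dimethyl-13-[(2E)-6-methylhepta-2,5-dien-2-yl]pentadeca-5,9-dienoate
Product: 26 methyl (5E,9E,13R)-2-(dimethoxyphosphoryl)-6,10-dimethyl-13-[(2E)-6-methylhepta-2,5-dien-2-yl]-15-oxopentadeca-5,9-dienoate
Conditions: Dess–Martin periodinane (1.3 equiv), NaHCO3, CH2Cl2, 0 °C → rt
Reagents that add atoms: none
Why: Dess–Martin oxidation of the primary alcohol to the aldehyde is neutral and spares the alkenes and the phosphonate; C4 is β to the new carbonyl and cannot epimerise.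

Step 13
Reactants: 26 methyl (5E,9E,13R)-2-(dimethoxyphosphoryl)-6,10-dimethyl-13-[(2E)-6-methylhepta-2,5-dien-2-yl]-15-oxopentadeca-5,9-dienoate
Product: 27 methyl (1E,4R,7E,11E)-7,11-dimethyl-4-[(2E)-6-methylhepta-2,5-dien-2-yl]cyclotetradeca-1,7,11-triene-1-carboxylate
Conditions: LiCl (10 equiv), DBU (5 equiv), MeCN, syringe-pump addition to 0.002 M, rt
Reagents that add atoms: none
Why: Intramolecular Horner–Wadsworth–Emmons olefination under Masamune–Roush conditions closes the 14-membered ring, and the α-alkyl phosphonoacetate gives the E enoate (CO2Me trans to C3) as in the target; both C2 epimers of 25/26 converge.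

**Compound list**
1 | 1-bromo-3-methylbut-2-ene (prenyl bromide) | CC(C)=CCBr | starting material
2 | prop-1-yn-1-ylmagnesium bromide | CC#C[Mg]Br | starting material
3 | 6-methylhept-5-en-2-yne | CC#CCC=C(C)C | intermediate
4 | chlorobis(cyclopentadienyl)[(2E)-6-methylhepta-2,5-dien-2-yl]zirconium | Cl[Zr](/C(C)=C/CC=C(C)C)(C1C=CC=C1)C1C=CC=C1 | intermediate (not isolated)
5 | (2E)-2-iodo-6-methylhepta-2,5-diene | I/C(C)=C/CC=C(C)C | intermediate
6 | (2E)-1,4-dibromobut-2-ene | BrC/C=C/CBr | starting material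
7 | [(2Z)-6-methylhepta-2,5-dien-2-yl]lithium (Li trans to the CH2 group, geometry of 5 retained) | [Li]/C(C)=C/CC=C(C)C | intermediate (not isolated)
8 | bromo[(2E)-6-methylhepta-2,5-dien-2-yl]magnesium | Br[Mg]/C(C)=C/CC=C(C)C | intermediate (not isolated)
9 | (3R,4E)-3-(bromomethyl)-4,8-dimethylnona-1,4,7-triene | C=C[C@H](/C(C)=C/CC=C(C)C)CBr | intermediate
10 | geranyl acetate, (2E)-3,7-dimethylocta-2,6-dien-1-yl acetate | CC(=O)OC/C=C(C)/CCC=C(C)C | starting material
11 | (2E,6E)-8-hydroxy-3,7-dimethylocta-2,6-dien-1-yl acetate | CC(=O)OC/C=C(C)/CC/C=C(C)/CO | intermediate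
12 | (2E,6E)-8-bromo-3,7-dimethylocta-2,6-dien-1-yl acetate | CC(=O)OC/C=C(C)/CC/C=C(C)/CBr | intermediate
13 | bromo[(2R,3E)-2-ethenyl-3,7-dimethylocta-3,6-dien-1-yl]magnesium | C=C[C@H](/C(C)=C/CC=C(C)C)C[Mg]Br | intermediate (not isolated)
14 | (2E,6E,10R,11E)-10-ethenyl-3,7,11,15-tetramethylhexadeca-2,6,11,14-tetraen-1-yl acetate | C=C[C@H](/C(C)=C/CC=C(C)C)CC/C(C)=C/CC/C(C)=C/COC(C)=O | intermediate
15 | 9-BBN adduct of 14 (9-borabicyclo[3.3.1]nonan-9-yl on the terminal carbon of the former vinyl group; C4 and all alkenes unchanged) | B1(CC[C@H](/C(C)=C/CC=C(C)C)CC/C(C)=C/CC/C(C)=C/COC(C)=O)C2CCCC1CCC2 | intermediate (not isolated)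
16 | (2E,6E,10R)-3,7-dimethyl-10-[(2E)-6-methylhepta-2,5-dien-2-yl]dodeca-2,6-diene-1,12-diol | OCC[C@H](/C(C)=C/CC=C(C)C)CC/C(C)=C/CC/C(C)=C/CO | intermediate
17 | (3R,6E,10E)-12-chloro-6,10-dimethyl-3-[(2E)-6-methylhepta-2,5-dien-2-yl]dodeca-6,10-dien-1-ol | OCC[C@H](/C(C)=C/CC=C(C)C)CC/C(C)=C/CC/C(C)=C/CCl | intermediate
18 | (methylsulfanyl)benzene (thioanisole) | CSc1ccccc1 | starting material
19 | (phenylsulfanyl)methyllithium | [Li]CSc1ccccc1 | intermediate (not isolated)
20 | (3R,6E,10E)-6,10-dimethyl-3-[(2E)-6-methylhepta-2,5-dien-2-yl]-13-(phenylsulfanyl)trideca-6,10-dien-1-ol | OCC[C@H](/C(C)=C/CC=C(C)C)CC/C(C)=C/CC/C(C)=C/CCSc1ccccc1 | intermediate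
21 | S-methyl-S-phenylsulfonium iodide of 20 (methylated at sulfur, otherwise unchanged) | OCC[C@H](/C(C)=C/CC=C(C)C)CC/C(C)=C/CC/C(C)=C/CC[S+](C)c1ccccc1.[I-] | intermediate (not isolated)
22 | (3R,6E,10E)-13-iodo-6,10-dimethyl-3-[(2E)-6-methylhepta-2,5-dien-2-yl]trideca-6,10-dien-1-ol | OCC[C@H](/C(C)=C/CC=C(C)C)CC/C(C)=C/CC/C(C)=C/CCI | intermediate
23 | trimethyl phosphonoacetate, methyl 2-(dimethoxyphosphoryl)acetate | COC(=O)CP(=O)(OC)OC | starting material
24 | sodium enolate of trimethyl phosphonoacetate | [Na+].COC(=O)[CH-]P(=O)(OC)OC | intermediate (not isolated)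
25 | methyl (5E,9E,13R)-2-(dimethoxyphosphoryl)-15-hydroxy-6,10-dimethyl-13-[(2E)-6-methylhepta-2,5-dien-2-yl]pentadeca-5,9-dienoate (both C2 epimers) | OCC[C@H](/C(C)=C/CC=C(C)C)CC/C(C)=C/CC/C(C)=C/CCC(C(=O)OC)P(=O)(OC)OC | intermediate
26 | methyl (5E,9E,13R)-2-(dimethoxyphosphoryl)-6,10-dimethyl-13-[(2E)-6-methylhepta-2,5-dien-2-yl]-15-oxopentadeca-5,9-dienoate (both C2 epimers) | O=CC[C@H](/C(C)=C/CC=C(C)C)CC/C(C)=C/CC/C(C)=C/CCC(C(=O)OC)P(=O)(OC)OC | intermediate
27 | methyl (1E,4R,7E,11E)-7,11-dimethyl-4-[(2E)-6-methylhepta-2,5-dien-2-yl]cyclotetradeca-1,7,11-triene-1-carboxylate | COC(=O)/C1=C/C[C@H](/C(C)=C/CC=C(C)C)CC/C(C)=C/CC/C(C)=C/CC1 | target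

**Step count and risks**

Total steps: 13. Longest linear sequence: 11 (steps 1–3, then 6–13); steps 4–5 form the convergent branch.

The three steps most likely to fail:

Step 3, the alkenyl SN2′ desymmetrisation, is untested for an sp2 Grignard reagent (SN2′/SN2 ratio and ee unknown). The fallback sets out from 5 and comes back at 9. Iodine–lithium exchange on 5 (t-BuLi, −78 °C) and borylation with 2-isopropoxy-4,4,5,5-tetramethyl-1,3,2-dioxaborolane give the pinacol alkenylboronate F1. A Rh(I)/chiral-diene catalysed substitutive alkenylation of commercial (2Z)-but-2-ene-1,4-diol (syn addition of alkenyl-Rh to the symmetric alkene, then β-hydroxide elimination) gives (2R,3E)-2-ethenyl-3,7-dimethylocta-3,6-dien-1-ol F2. Appel bromination (CBr4, PPh3) then returns to 9.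

Step 6 depends on a homoallylic Grignard reagent that can rearrange through a cyclopropylcarbinyl species, and on chemoselectivity against the acetate. The fallback sets out from 9 and comes back at 14. Displacement with sodium benzenesulfinate (DMF, NaI cat., 70 °C) gives the sulfone F3. Its α-lithio derivative (n-BuLi, THF, −78 °C) is alkylated by 12 to give the coupled sulfone F4. Reductive desulfonylation (Na/Hg, Na2HPO4, MeOH–THF, −20 °C) returns to 14.

Step 13, the macrocyclic HWE, may give oligomers or E/Z mixtures. The fallback sets out from 16 and comes back at 27, closing the ring at C14–C1 instead. MnO2 oxidises only the allylic alcohol of 16 to the enal F5. Methylenation (Ph3P=CH2, 2.2 equiv) gives the 1,3-diene alcohol F6, and Dess–Martin oxidation gives the aldehyde F7. Wittig reaction with methyl bromo(triphenylphosphoranylidene)acetate gives the (Z)-α-bromo enoate F8. 9-BBN adds to the terminal diene carbon to give the borane F9. Intramolecular B-alkyl Suzuki–Miyaura coupling (Pd(dppf)Cl2, AsPh3, Cs2CO3, DMF–THF–H2O, 0.002 M) with retention at C1 gives 27.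

Further compounds
F1 | step 3 | 4,4,5,5-tetramethyl-2-[(2Z)-6-methylhepta-2,5-dien-2-yl]-1,3,2-dioxaborolane (boron trans to the CH2 group) | CC1(C)OB(OC1(C)C)/C(C)=C/CC=C(C)C
F2 | step 3 | (2R,3E)-2-ethenyl-3,7-dimethylocta-3,6-dien-1-ol | C=C[C@H](/C(C)=C/CC=C(C)C)CO
F3 | step 6 | {[(2R,3E)-2-ethenyl-3,7-dimethylocta-3,6-dien-1-yl]sulfonyl}benzene | C=C[C@H](/C(C)=C/CC=C(C)C)CS(=O)(=O)c1ccccc1
F4 | step 6 | (2E,6E,10R,11E)-10-ethenyl-3,7,11,15-tetramethyl-9-(phenylsulfonyl)hexadeca-2,6,11,14-tetraen-1-yl acetate (both C9 epimers) | C=C[C@H](/C(C)=C/CC=C(C)C)C(C/C(C)=C/CC/C(C)=C/COC(C)=O)S(=O)(=O)c1ccccc1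
F5 | step 13 | (2E,6E,10R)-12-hydroxy-3,7-dimethyl-10-[(2E)-6-methylhepta-2,5-dien-2-yl]dodeca-2,6-dienal | OCC[C@H](/C(C)=C/CC=C(C)C)CC/C(C)=C/CC/C(C)=C/C=O
F6 | step 13 | (3R,6E,10E)-6,10-dimethyl-3-[(2E)-6-methylhepta-2,5-dien-2-yl]trideca-6,10,12-trien-1-ol | OCC[C@H](/C(C)=C/CC=C(C)C)CC/C(C)=C/CC/C(C)=C/C=C
F7 | step 13 | (3R,6E,10E)-6,10-dimethyl-3-[(2E)-6-methylhepta-2,5-dien-2-yl]trideca-6,10,12-trienal | O=CC[C@H](/C(C)=C/CC=C(C)C)CC/C(C)=C/CC/C(C)=C/C=C
F8 | step 13 | methyl (2Z,5R,8E,12E)-2-bromo-8,12-dimethyl-5-[(2E)-6-methylhepta-2,5-dien-2-yl]pentadeca-2,8,12,14-tetraenoate | COC(=O)/C(Br)=C/C[C@H](/C(C)=C/CC=C(C)C)CC/C(C)=C/CC/C(C)=C/C=C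
F9 | step 13 | 9-BBN adduct of F8 (9-borabicyclo[3.3.1]nonan-9-yl on C15, the former terminal diene carbon) | COC(=O)/C(Br)=C/C[C@H](/C(C)=C/CC=C(C)C)CC/C(C)=C/CC/C(C)=C/CCB1C2CCCC1CCC2
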